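(Readings and results come from a simulation for an exercise; noise was put on by code.)

The constants are hidden, so I start from what the two earlier runs give directly: a clock.

common to all: substrate 1.5 M

|  | solid reagent | temperature | remark | time |
|---|---|---|---|---|
| dawn | 1.1 M | −10 °C | run made earlier |  |
| dusk | 1.1 M | 1 °C | run made earlier |  |
| amber | 2.25 M | 5 °C |  | 4.0 d |
| blue | 2.25 M | −15 °C |  | 4.0 d |
| grey | 2.25 M |  | at 5 °C until 20 h, from then on at −15 °C | 4.0 d |

| run | time / d | target / % |
|---|---|---|
| dawn | 0.500 | 2.1 |
| dawn | 1.67 | 13.9 |
| dawn | 2.50 | 22.3 |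
| dawn | 4.00 | 31.2 |
| dawn | 6.00 | 34.7 |
| dawn | 8.00 | 36.7 |
| dawn | 10.0 | 36.8 |
| dusk | 0.250 | 2.7 |
| dusk | 0.833 | 14.9 |
| dusk | 1.25 | 22.1 |
| dusk | 2.08 | 30.1 |
| dusk | 3.00 | 32.4 |
| dusk | 4.00 | 34.3 |
| dusk | 5.00 | 34.8 |

(readings scatter by 0.3 percentage points)

- as a solid, counted per litre of solution: solid reagent
- candidate steps: substrate + partner <-> intermediate; intermediate -> target; target <-> isomer of the product; solid reagent <-> partner
- at the start none of the solid reagent is in solution

* which flask leads in amount of target, in percent of the substrate charged ("all alike" within 1.5 percentage points) (amber / blue / grey / all alike)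
* how much target is there at the end, in percent of the substrate charged: amber
* how much target is there at the end, in percent of the substrate charged: blue
* how much target is there at the end, in percent of the substrate charged: grey

Dawn's target starts slowly, 2.1% at 0.500 d, then runs straight, gaining 8.4 percentage points in the 0.830 d up to 2.50 d. It bends before 4.00 d and levels at 36.8%. Dusk passes the same mid-rise level in less time: it reads 22.1% at 1.25 d, where dawn reads 22.3% at 2.50 d, so at this level its clock runs 2.00 times as fast. This factor rests on one pair of readings, and the two curves differ in shape and level: at doubled times dusk reads 14.9% against 13.9% early and 34.8% against 36.8% late, with a scatter of 0.3 points. I therefore trust the clock best in the rise and take it as rough past the bend.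

I assume this factor repeats over equal steps of temperature and define the clock factor f, the dawn days that one day at temperature T is worth: the dawn-to-dusk factor raised to the power (T − T_dawn)/(T_dusk − T_dawn). This gives f = 2.57 at 5 °C and f = 0.730 at −15 °C. The dawn-equivalent time θ is the sum of f times the days spent at each temperature.

Blue reaches θ = 2.92 d, on dawn's curve between 2.50 d and 4.00 d, so I interpolate 24.8%. Grey reaches θ = 4.46 d, past the bend, which gives 32.0%. Amber reaches θ = 10.3 d, beyond dawn's last reading. Dawn charges less solid reagent than substrate, so I read that reagent as dawn's limiting reagent; it can carry 73.3% of the substrate, and dawn's level is 50.2% of that. Amber charges more solid reagent than substrate, so the same share of the whole charge gives amber 50.2%.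

The forecast, citing “dissolution-limited supply”, says 46% for amber, 26.5% for blue and 40% for grey, with amber ahead, and its grey stands above my 32.0%.

The flasks give 44.6% for amber, 21.5% for blue and 29.4% for grey, and amber leads.

    substrate + partner ⇌ intermediate (K = 0.250 L mol⁻¹, k = 0.430 L mol⁻¹ h⁻¹, Ea = 69.0 kJ mol⁻¹, ΔH = −64.0 kJ mol⁻¹)
    intermediate → target (k = 0.250 h⁻¹, Ea = 97.0 kJ mol⁻¹)
    target ⇌ isomer of the product (K = 0.980, k = 0.0720 h⁻¹, Ea = 89.0 kJ mol⁻¹, ΔH = 2.00 kJ mol⁻¹)
    solid reagent ⇌ partner, rate k4*(cs4 - [partner]) while solid is left; crystals form when [partner] > cs4 (solubility = 0.500 M, k = 0.190 h⁻¹)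
    (constants at 5 °C)

My clock reads high on both cold flasks, by 3.3 points on blue and 2.6 points on grey. In amber, the main reason that target stands where it does is the reaction of target to isomer of the product, both ways: amber holds 44.6% with that reaction and 85.6% without it.

Grey left until 6.0 d reaches θ = 5.91 d, beside dawn's 34.7% at 6.00 d. That flask holds 37.0%.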